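Everything rests on cutting two bonds of the phthalide at once, C3–C3a and C1–C7a. Ring A bears the carbinol carbon C3 at C3a and the carbonyl carbon C1 at the adjacent C7a, which is itself ortho to the C7 methoxy group. This is the 1,2,3-array left when 3,5-dimethoxybenzyne is attacked by a carbanion at its unhindered terminus and the aryl anion then captures an acyl group. In one operation an enantioenriched α-lithiated O-alkyl carbamate plays both roles, setting the C3 configuration and handing its own carbamoyl group over from O2 as C1. The precursor is a linear tridecyl N,N-diisopropylcarbamate holding C10' as a silyl ether and C13' as a dioxolane.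

Key step: step 9

Numbering: phthalide C1 (C=O), O2, C3, C3a, C4–C7, C7a (ring A is the benzene ring); side chain C1'–C14'. The target is (3S,10'R).
Assumption: carbanion 14 attacks the aryne with retention, as non-benzylic lithiated carbamates do with other electrophiles, hence (+)-sparteine. If inversion were found, (−)-sparteine would be used with no other change.

Step 1
Reactants: 1 hex-5-en-2-one
Product: 2 2-(but-3-en-1-yl)-2-methyl-1,3-dioxolane
Conditions: ethylene glycol, TsOH·H2O (cat.), toluene, reflux, Dean–Stark
Reagents that add atoms: ethylene glycol, OCCO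
Why: Acid-catalysed ketalisation driven by azeotropic removal of water; the remote terminal alkene takes no part.

Step 2
Reactants: 2 2-(but-3-en-1-yl)-2-methyl-1,3-dioxolane
Product: 3 rac-2-methyl-2-[2-(oxiran-2-yl)ethyl]-1,3-dioxolane
Conditions: mCPBA, CH2Cl2, 0 °C to rt
Reagents that add atoms: mCPBA, OOC(=O)c1cccc(Cl)c1
Why: Prilezhaev epoxidation of the only alkene; the racemate is accepted because the next step resolves it, and the dioxolane survives the weakly acidic anhydrous medium.

Step 3
Reactants: 3 rac-2-methyl-2-[2-(oxiran-2-yl)ethyl]-1,3-dioxolane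
Product: 4 2-methyl-2-{2-[(2S)-oxiran-2-yl]ethyl}-1,3-dioxolane
Conditions: (S,S)-Co(salen)(OAc) (0.5 mol %; salen = N,N'-bis(3,5-di-tert-butylsalicylidene)cyclohexane-1,2-diaminate, trivalent cobalt), H2O (0.55 equiv), neat, 0 °C to rt
Reagents that add atoms: none
Why: Jacobsen hydrolytic kinetic resolution: by the established sense for alkyl oxiranes the (S,S)-catalyst hydrates the (R)-epoxide much faster, so the unreacted (S)-epoxide, whose stereocentre becomes C10', should be recovered enantiopure and is easily separated from the polar diol.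

Step 4
Reactants: 5 9-bromononan-1-ol; 6 N,N-diisopropylcarbamoyl chloride
Product: 7 9-bromononyl N,N-diisopropylcarbamate
Conditions: Et3N, DMAP (cat.), CH2Cl2, 40 °C
Reagents that add atoms: none
Why: Carbamate formation by DMAP-catalysed O-acylation of the primary alcohol; the primary bromide should not be displaced by the hindered amine under these mild conditions.

Step 5
Reactants: 7 9-bromononyl N,N-diisopropylcarbamate; 4 2-methyl-2-{2-[(2S)-oxiran-2-yl]ethyl}-1,3-dioxolane
Product: 9 (11R)-11-hydroxy-13-(2-methyl-1,3-dioxolan-2-yl)tridecyl N,N-diisopropylcarbamate, via Grignard reagent 8 (not isolated)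
Conditions: Mg, THF, rt to 40 °C; then CuI (10 mol %), 4, −30 to 0 °C; H2O
Reagents that add atoms: none
Why: Copper-catalysed SN2 opening of a terminal epoxide by a Grignard reagent at the unsubstituted carbon leaves the C–O stereocentre untouched (the descriptor changes from S to R only through the CIP ranking), and the hindered carbamate and the ketal are inert to RMgBr.

Step 6
Reactants: 9 (11R)-11-hydroxy-13-(2-methyl-1,3-dioxolan-2-yl)tridecyl N,N-diisopropylcarbamate
Product: 10 (11R)-11-(tert-butyldimethylsilyloxy)-13-(2-methyl-1,3-dioxolan-2-yl)tridecyl N,N-diisopropylcarbamate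
Conditions: TBSCl, imidazole, DMF, rt
Reagents that add atoms: TBSCl, CC(C)(C)[Si](C)(C)Cl
Why: Standard imidazole-promoted silylation of the secondary alcohol gives an ether that withstands alkyllithiums at −78 °C and falls in the final acid step.

Step 7
Reactants: 11 3,5-dimethoxyphenol
Product: 12 2-iodo-3,5-dimethoxyphenol
Conditions: N-iodosuccinimide (1.0 equiv), CH2Cl2, −20 to 0 °C
Reagents that add atoms: N-iodosuccinimide, O=C1CCC(=O)N1I
Why: Electrophilic aromatic iodination of an activated phenol: C2 and C6 (ortho to OH, para to a methoxy group) are equivalent and less crowded than C4 between the two methoxy groups, and one equivalent of reagent at low temperature should limit double iodination.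

Step 8
Reactants: 12 2-iodo-3,5-dimethoxyphenol
Product: 13 2-iodo-3,5-dimethoxyphenyl trifluoromethanesulfonate
Conditions: Tf2O, pyridine, CH2Cl2, 0 °C
Reagents that add atoms: triflic anhydride, O=S(=O)(OS(=O)(=O)C(F)(F)F)C(F)(F)F
Why: O-Sulfonylation of the phenol puts the nucleofuge next to iodine, giving the classical ortho-iodoaryl triflate type of aryne precursor that fragments at −78 °C.

Step 9
Reactants: 10 (11R)-11-(tert-butyldimethylsilyloxy)-13-(2-methyl-1,3-dioxolan-2-yl)tridecyl N,N-diisopropylcarbamate; 13 2-iodo-3,5-dimethoxyphenyl trifluoromethanesulfonate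
Product: 18 2-[(1S,11R)-11-(tert-butyldimethylsilyloxy)-1-hydroxy-13-(2-methyl-1,3-dioxolan-2-yl)tridecyl]-4,6-dimethoxy-N,N-diisopropylbenzamide, via lithiated carbamate 14 (not isolated), via 3,5-dimethoxybenzyne 15 (not isolated), via aryllithium 16 (not isolated), via lithium alkoxide 17 (not isolated)
Conditions: s-BuLi (1.3 equiv), (+)-sparteine (1.4 equiv), Et2O, −78 °C, 5 h; then n-BuLi (hexanes) and 13 (Et2O, modest excess) fed in parallel by syringe pumps, n-BuLi slightly ahead, −78 °C; −78 °C to rt; H2O
Reagents that add atoms: none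
Why: Proposed new method: s-BuLi bound to (+)-sparteine removes the pro-R hydrogen at C3 (sparteine-mediated asymmetric deprotonation of an O-alkyl carbamate) to give the chelated, configurationally stable carbanion 14, while sacrificial n-BuLi performs the iodine–lithium exchange on 13 and the ortho-lithio triflate collapses at once to aryne 15. Carbanion 14 adds to the aryne carbon remote from the flanking methoxy group (future C3a), which places lithium on C7a in 16; this aryllithium attacks the neighbouring carbamate carbonyl through a five-membered, 5-exo-trig transition state and C1–O2 cleavage releases alkoxide 17, so C3a–C3 and C7a–C1 are made in one flask and no ring persists. The closest known reaction types are the retentive electrophilic substitution of sparteine-complexed lithiated alkyl carbamates, the carbometalation of 3-methoxyarynes with capture of an electrophile ortho to the methoxy group, and the anionic homo-Fries (1,4 O-to-C) carbamoyl shift of ortho-lithiated benzyl carbamates; their merger with an aryne as the electrophile is untested. The C3 stereocentre is controlled by the diamine in the deprotonation and by the retentive course expected of a non-benzylic, pyramidal α-oxy organolithium, so that (R)-14 gives (S)-C3, while C10' is a remote spectator. Regioselectivity comes from the C7 methoxy group, whose inductive pull and distortion of the aryne direct the nucleophile to the far terminus and leave the anion next to oxygen. The chemoselectivity needed is that n-BuLi, not 14, reaches the iodine of 13 and that 14, not n-BuLi, reaches the aryne, which the parallel feed is meant to secure (the unhindered alkyllithium wins the exchange on rate, the carbanion wins the aryne on concentration); silyl ether, dioxolane and the n-BuI formed are inert at −78 °C.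

Step 10
Reactants: 18 2-[(1S,11R)-11-(tert-butyldimethylsilyloxy)-1-hydroxy-13-(2-methyl-1,3-dioxolan-2-yl)tridecyl]-4,6-dimethoxy-N,N-diisopropylbenzamide
Product: 19 (3S)-3-[(10R)-10-hydroxy-13-oxotetradecyl]-5,7-dimethoxyphthalide
Conditions: 3 M aq HCl, 1,4-dioxane, 80 °C
Reagents that add atoms: water, O
Why: Acid-catalysed lactonisation of the ortho-hydroxyalkyl benzamide (intramolecular acyl substitution, helped by strain release and protonation of the departing amine) runs alongside ketal hydrolysis and silyl ether cleavage; C3 should hold because both methoxy groups are meta to C3a and the ortho acyl group disfavours a benzylic cation, and C10' is not touched.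

Step 11
Reactants: 19 (3S)-3-[(10R)-10-hydroxy-13-oxotetradecyl]-5,7-dimethoxyphthalide
Product: 20 (3S)-3-[(10R)-10-acetoxy-13-oxotetradecyl]-5,7-dimethoxyphthalide (CNP0131579.2)
Conditions: Ac2O, pyridine, DMAP (cat.), CH2Cl2, rt
Reagents that add atoms: acetic anhydride, CC(=O)OC(C)=O
Why: DMAP-catalysed acetylation of the only free hydroxyl drains the open hydroxy ketone from its equilibrium with the cyclic hemiketal, and the mild base should not epimerise C3.

Compound list
1 | hex-5-en-2-one | C=CCCC(C)=O | starting material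
2 | 2-(but-3-en-1-yl)-2-methyl-1,3-dioxolane | C=CCCC1(C)OCCO1 | intermediate
3 | rac-2-methyl-2-[2-(oxiran-2-yl)ethyl]-1,3-dioxolane | CC1(CCC2CO2)OCCO1 | intermediate
4 | 2-methyl-2-{2-[(2S)-oxiran-2-yl]ethyl}-1,3-dioxolane | CC1(CC[C@H]2CO2)OCCO1 | intermediate
5 | 9-bromononan-1-ol | OCCCCCCCCCBr | starting material
6 | N,N-diisopropylcarbamoyl chloride | CC(C)N(C(C)C)C(Cl)=O | starting material
7 | 9-bromononyl N,N-diisopropylcarbamate | CC(C)N(C(C)C)C(=O)OCCCCCCCCCBr | intermediate
8 | [9-(N,N-diisopropylcarbamoyloxy)nonyl]magnesium bromide | CC(C)N(C(C)C)C(=O)OCCCCCCCCC[Mg]Br | intermediate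
9 | (11R)-11-hydroxy-13-(2-methyl-1,3-dioxolan-2-yl)tridecyl N,N-diisopropylcarbamate | CC(C)N(C(C)C)C(=O)OCCCCCCCCCC[C@H](CCC1(C)OCCO1)O | intermediate
10 | (11R)-11-(tert-butyldimethylsilyloxy)-13-(2-methyl-1,3-dioxolan-2-yl)tridecyl N,N-diisopropylcarbamate | CC(C)N(C(C)C)C(=O)OCCCCCCCCCC[C@H](CCC1(C)OCCO1)O[Si](C)(C)C(C)(C)C | intermediate
11 | 3,5-dimethoxyphenol | COc1cc(O)cc(OC)c1 | starting material
12 | 2-iodo-3,5-dimethoxyphenol | COc1cc(O)c(I)c(OC)c1 | intermediate
13 | 2-iodo-3,5-dimethoxyphenyl trifluoromethanesulfonate | COc1cc(OC)c(I)c(OS(=O)(=O)C(F)(F)F)c1 | intermediate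
14 | (1R,11R)-1-lithio derivative of 10, held as its (+)-sparteine complex | CC(C)N(C(C)C)C(=O)O[C@H]([Li])CCCCCCCCC[C@H](CCC1(C)OCCO1)O[Si](C)(C)C(C)(C)C | intermediate
15 | 3,5-dimethoxybenzyne | COC1=CC(OC)=CC#C1 | intermediate
16 | (1S,11R)-11-(tert-butyldimethylsilyloxy)-1-(2-lithio-3,5-dimethoxyphenyl)-13-(2-methyl-1,3-dioxolan-2-yl)tridecyl N,N-diisopropylcarbamate | COc1cc(OC)c([Li])c(c1)[C@@H](OC(=O)N(C(C)C)C(C)C)CCCCCCCCC[C@H](CCC1(C)OCCO1)O[Si](C)(C)C(C)(C)C | intermediate
17 | lithium alkoxide of 18 | COc1cc(OC)c(C(=O)N(C(C)C)C(C)C)c(c1)[C@@H](O[Li])CCCCCCCCC[C@H](CCC1(C)OCCO1)O[Si](C)(C)C(C)(C)C | intermediate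
18 | 2-[(1S,11R)-11-(tert-butyldimethylsilyloxy)-1-hydroxy-13-(2-methyl-1,3-dioxolan-2-yl)tridecyl]-4,6-dimethoxy-N,N-diisopropylbenzamide | COc1cc(OC)c(C(=O)N(C(C)C)C(C)C)c(c1)[C@@H](O)CCCCCCCCC[C@H](CCC1(C)OCCO1)O[Si](C)(C)C(C)(C)C | intermediate
19 | (3S)-3-[(10R)-10-hydroxy-13-oxotetradecyl]-5,7-dimethoxyphthalide | COc1cc(OC)c2c(c1)[C@H](CCCCCCCCC[C@H](CCC(C)=O)O)OC2=O | intermediate
20 | (3S)-3-[(10R)-10-acetoxy-13-oxotetradecyl]-5,7-dimethoxyphthalide | COc1cc(OC)c2c(c1)[C@H](CCCCCCCCC[C@H](CCC(C)=O)OC(C)=O)OC2=O | target

Total step count: 11. Longest linear sequence: 8 (steps 1, 2, 3, 5, 6, 9, 10, 11).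

Steps most likely to fail

Risk 1, step 9 (the labelled step).
- What may go wrong: the carbanion may be spent in iodine–lithium exchange with the aryne source instead of in addition. Butyllithium may outrun it for the aryne. The carbamoyl transfer may lag behind proton or iodine transfer to the aryllithium. The configuration at C3 may erode.
- Fallback: known lithiation–borylation chemistry, setting out from 10 and returning at 18.
- 2,4-Dimethoxybenzoyl chloride and diisopropylamine (CH2Cl2, 0 °C) give N,N-diisopropyl-2,4-dimethoxybenzamide F1.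
- Amide-directed ortho-lithiation (s-BuLi, TMEDA, THF, −78 °C) and a quench with 2-isopropoxy-4,4,5,5-tetramethyl-1,3,2-dioxaborolane give N,N-diisopropyl-2,4-dimethoxy-6-(4,4,5,5-tetramethyl-1,3,2-dioxaborolan-2-yl)benzamide F2.
- Carbanion 14, made from 10 as in step 9, is trapped by F2 at −78 °C with retention as the lithium boronate complex F3.
- On warming (MgBr2·OEt2 if needed) the aryl group migrates from boron to C3 with inversion, a Matteson-type 1,2-metalate rearrangement that expels the carbamate and gives the secondary benzylic pinacol boronic ester F4.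
- NaOH/H2O2 then turns C–B into C–OH with retention and gives 18, with (S)-C3 from the same (+)-sparteine.

Risk 2, step 10.
- What may go wrong: acyl transfer out of the doubly ortho-flanked diisopropylamide may be slow. Long heating in acid would then let the freed γ-hydroxy ketone dehydrate through its cyclic hemiketal.
- Fallback: a redox route that avoids hot acid, setting out from 18 and returning at 19.
- LiNH2BH3 (THF, 0 °C to rt) reduces the amide to (1S,11R)-11-(tert-butyldimethylsilyloxy)-1-[2-(hydroxymethyl)-3,5-dimethoxyphenyl]-13-(2-methyl-1,3-dioxolan-2-yl)tridecan-1-ol F5.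
- TEMPO (cat.) with PhI(OAc)2 in CH2Cl2 oxidises the primary benzylic alcohol selectively. The lactol that forms with the C3 hydroxyl is oxidised on to (3S)-3-[(10R)-10-(tert-butyldimethylsilyloxy)-12-(2-methyl-1,3-dioxolan-2-yl)dodecyl]-5,7-dimethoxyphthalide F6.
- 1 M HCl in THF at rt then removes the ketal and the silyl ether to give 19.

Risk 3, step 7.
- What may go wrong: poor positional selectivity (attack at C4 between the methoxy groups) and over-iodination.
- Fallback: directed ortho-metalation, setting out from 11 and returning at 12.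
- NaH and N,N-diethylcarbamoyl chloride (THF) give 3,5-dimethoxyphenyl N,N-diethylcarbamate F7.
- s-BuLi/TMEDA (THF, −78 °C) lithiates C2, where the carbamate and methoxy groups cooperate, and I2 gives 2-iodo-3,5-dimethoxyphenyl N,N-diethylcarbamate F8.
- NaOH in refluxing EtOH cleaves the carbamate to 12.

Further compounds
F1 | step 9 | N,N-diisopropyl-2,4-dimethoxybenzamide | COc1ccc(C(=O)N(C(C)C)C(C)C)c(OC)c1
F2 | step 9 | N,N-diisopropyl-2,4-dimethoxy-6-(4,4,5,5-tetramethyl-1,3,2-dioxaborolan-2-yl)benzamide | COc1cc(B2OC(C)(C)C(C)(C)O2)c(C(=O)N(C(C)C)C(C)C)c(OC)c1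
F3 | step 9 | lithium boronate complex of 14 and F2 | [Li+].COc1cc(c(C(=O)N(C(C)C)C(C)C)c(OC)c1)[B-]1(OC(C)(C)C(C)(C)O1)[C@@H](OC(=O)N(C(C)C)C(C)C)CCCCCCCCC[C@H](CCC1(C)OCCO1)O[Si](C)(C)C(C)(C)C
F4 | step 9 | secondary benzylic pinacol boronic ester (boron in place of the C3 hydroxyl of 18) | COc1cc(OC)c(C(=O)N(C(C)C)C(C)C)c(c1)[C@@H](B1OC(C)(C)C(C)(C)O1)CCCCCCCCC[C@H](CCC1(C)OCCO1)O[Si](C)(C)C(C)(C)C
F5 | step 10 | (1S,11R)-11-(tert-butyldimethylsilyloxy)-1-[2-(hydroxymethyl)-3,5-dimethoxyphenyl]-13-(2-methyl-1,3-dioxolan-2-yl)tridecan-1-ol | COc1cc(OC)c(CO)c(c1)[C@@H](O)CCCCCCCCC[C@H](CCC1(C)OCCO1)O[Si](C)(C)C(C)(C)C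
F6 | step 10 | (3S)-3-[(10R)-10-(tert-butyldimethylsilyloxy)-12-(2-methyl-1,3-dioxolan-2-yl)dodecyl]-5,7-dimethoxyphthalide | COc1cc(OC)c2c(c1)[C@H](CCCCCCCCC[C@H](CCC1(C)OCCO1)O[Si](C)(C)C(C)(C)C)OC2=O
F7 | step 7 | 3,5-dimethoxyphenyl N,N-diethylcarbamate | CCN(CC)C(=O)Oc1cc(OC)cc(OC)c1
F8 | step 7 | 2-iodo-3,5-dimethoxyphenyl N,N-diethylcarbamate | CCN(CC)C(=O)Oc1cc(OC)cc(OC)c1I
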